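The readings are calculated from invented constants, noise included.

Once the feed has ended, the electrophile charge is either still standing or has reacted, so the part reacted is the charge minus what stands, and c turns on how fast that standing amount falls.

in all of them: electrophile 0.10 M (fed, over 12 h)

|  | nucleophile | buffer base | buffer acid | remark | time |
|---|---|---|---|---|---|
| autumn | 0.12 M | 0.10 M | 0.010 M | the very flask that is asked about, followed so far |  |
| dawn | 0.12 M | 0.067 M | 0.010 M | run made earlier |  |
| flask | 0.120 M | 0.100 M | 0.0100 M |  | 40 h |

| run | time / h | electrophile / % | product / % |
|---|---|---|---|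
| autumn | 2.50 | 20.1 | 1.1 |
| autumn | 8.00 | 57.6 | 8.2 |
| autumn | 12.0 | 82.0 | 13.9 |
| autumn | 20.0 | 66.9 | 22.9 |
| dawn | 8.00 | 57.4 | 6.8 |
| dawn | 15.0 | 75.1 | 17.6 |
| dawn | 20.0 | 67.3 | 22.3 |
| dawn | 30.0 | 55.8 | 27.1 |

(each reading ± 0.5 percentage points)

- the earlier runs were read with a standard deviation of 0.5 percentage points
- the earlier runs do not show the pH; that part of a forecast is a guess
- percentages count the whole charge, also what has not yet gone in

1. part of the electrophile that has reacted at 40 h
2. pH of the solution at 40 h

A steady feed over 12 h delivers its portions on average at 6.00 h, so the electrophile's mean age at any time after the end of the feed is that time less 6.00 h. The dawn run, with less buffer base, read 67.3% at 20.0 h where the autumn flask read 66.9%, a gap of 0.4 percentage points against a scatter of 0.5 points, so the dawn run can stand in for the autumn flask's later course. At 30.0 h the dawn run holds 55.8% at a mean age of 24.0 h, which gives 28.5 h. This is the mean-age half-life, the age at which half the charge would stand if the decay were first-order from mid-feed. The autumn flask at 20.0 h gives 24.1 h, so the reading from the later time is longer.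

At 40 h the mean age is 34.0 h, and a reckoning made here with 28.5 h leaves 43.8%, so c comes to 56.2%. That may stand on the high side, since the reading from the later time was the longer. The forecast gives 54.5%, lower than this reckoning, and pH 7.2, which it calls “purely a guess”.

The flask gives 51.2% and pH 8.55. The forecast's c lies within its margin, and its pH lies below the flask's.

    nucleophile ⇌ dormant form (K = 1.90, k = 5.30 × 10⁻⁴ min⁻¹)
    2 electrophile → homo dimer (k = 0.00120 L mol⁻¹ min⁻¹)
    buffer acid ⇌ buffer base + acid, settled at all times (K = 5.00 × 10⁻⁸ M)
    electrophile + nucleophile → acid + product + leaving group (k = 0.00580 L mol⁻¹ min⁻¹)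
    protonated nucleophile ⇌ nucleophile + acid, settled at all times (K = 1.30 × 10⁻⁹ M)

The flask's 51.2% means a mean-age half-life of 32.8 h, longer than the dawn reading, while the neighbour with c(nucleophile) at 0.20 M has 23.6 h, shorter than the flask's. At 40.0 h the flask uses electrophile on the way to product at 0.81 of the rate on the way to homo dimer, with less of the nucleophile charge free, 14%, than of the electrophile charge, 49%.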